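The ester oxygen at C6 and the epoxide oxygen at C9 lie on the same face of the seven-membered ring, 1,4-related across C7–C8, so both are traced back to one 6,9-endoperoxide. A singlet-oxygen (4+2) cycloaddition to the ring-locked C6=C7–C8=C9 diene should form both C–O bonds and both stereocentres in one operation, on the face opposite the C1 angular methyl, and leave the C7=C8 alkene for closing the epoxide from O9. The precursor is the trans-fused hydroazulene diene with the five-membered ring finished (C2 acetate, C4 carbinol capped as a silyl ether so that it shields the methyl face); it comes from a cyclopentane by diene–ene ring-closing metathesis.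

Key step: step 16

Remark: atoms carry the target's numbering from the first cyclopentane onward (C1 quaternary methyl carbon, C2 acetoxy carbon, C4 carbinol, C5 ring-fusion CH, C6 ester carbon, C8 and C9 epoxide carbons, C10 methylene); α is the face of H5, β the face of the C1 methyl; R/S labels given with "C" refer to these atom numbers.
Remark: enone 4 and enynol 1 are taken to be purchasable in the configurations shown.

Step 1
Reactants: 1 (2Z)-3-methylpent-2-en-4-yn-1-ol
Product: 2 (2Z)-3-methylpenta-2,4-dien-1-ol
Conditions: H2 (1 atm), Pd/CaCO3 poisoned with Pb(OAc)2 (Lindlar catalyst), quinoline, EtOAc, rt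
Reagents that add atoms: none
Why: Lindlar semi-hydrogenation of the terminal alkyne should stop at the vinyl group and leave the trisubstituted (Z)-alkene, the future C8=C9 bond, untouched.

Step 2
Reactants: 2 (2Z)-3-methylpenta-2,4-dien-1-ol
Product: 3 (3Z)-5-bromo-3-methylpenta-1,3-diene
Conditions: PBr3 (0.4 equiv), pyridine (cat.), Et2O, −20 °C; used at once
Reagents that add atoms: phosphorus tribromide, BrP(Br)Br
Why: SN2 displacement of the primary allylic phosphite by bromide at low temperature should give the allylic bromide with the Z geometry retained.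

Step 3
Reactants: 4 (4S)-4-[(tert-butyldimethylsilyl)oxy]cyclopent-2-en-1-one
Product: 5 (4S)-4-[(tert-butyldimethylsilyl)oxy]-2-iodocyclopent-2-en-1-one
Conditions: I2, pyridine/CH2Cl2, 0 °C → rt
Reagents that add atoms: iodine, II
Why: Johnson α-iodination (pyridine-mediated addition, iodination and elimination) functionalises the enone α-carbon, the future C1, without touching the silyloxy stereocentre.

Step 4
Reactants: 5 α-iodoenone; 6 methylzinc chloride
Product: 7 (4S)-4-[(tert-butyldimethylsilyl)oxy]-2-methylcyclopent-2-en-1-one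
Conditions: Pd2(dba)3 (2.5 mol %), P(2-furyl)3 (10 mol %), THF/DMF, rt
Reagents that add atoms: methylzinc chloride (6), C[Zn]Cl
Why: Negishi coupling of the α-iodoenone installs the C1 methyl under neutral conditions that do not eliminate the β-silyloxy group.

Step 5
Reactants: 7 2-methyl enone; 8 vinylmagnesium bromide
Product: 9 silyl enol ether with C5 vinyl β and C4 OTBS α
Conditions: CuBr·SMe2 (0.2 equiv), Me3SiCl, THF, −78 °C; Et3N, pentane work-up
Reagents that add atoms: vinylmagnesium bromide (8), C=C[Mg]Br; chlorotrimethylsilane, C[Si](C)(C)Cl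
Why: Copper-catalysed, silyl-chloride-accelerated 1,4-addition should deliver the vinyl group (C6) to C5 anti to the C4 silyloxy group, as in prostaglandin syntheses, and trap the enolate regiospecifically before the silyloxy group can be eliminated.

Step 6
Reactants: 9 silyl enol ether; 3 (3Z)-5-bromo-3-methylpenta-1,3-diene
Product: 11 (2S,3S,4S)-4-[(tert-butyldimethylsilyl)oxy]-2-methyl-2-[(2Z)-3-methylpenta-2,4-dien-1-yl]-3-vinylcyclopentan-1-one, via lithium enolate 10 (not isolated)
Conditions: MeLi, THF, 0 °C; then 3, DMPU, −78 → −30 °C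
Reagents that add atoms: (3Z)-5-bromo-3-methylpenta-1,3-diene (3), C=C/C(C)=C\CBr
Why: Stork cleavage of the silyl enol ether gives the regiodefined lithium enolate, and its SN2 C-alkylation by the allylic bromide anti to the adjacent C5 vinyl group should set the C1 quaternary centre with the C10 chain trans to C6.

Step 7
Reactants: 11 C2 ketone
Product: 12 C2 ethylene ketal of 11
Conditions: Me3SiOCH2CH2OSiMe3, Me3SiOTf (cat.), CH2Cl2, −78 → −20 °C
Reagents that add atoms: 1,2-bis(trimethylsilyloxy)ethane, C[Si](C)(C)OCCO[Si](C)(C)C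
Why: Noyori ketalisation under aprotic, cold conditions masks the C2 ketone, so that C4 can later be a ketone without forming an enolisable 1,3-diketone, and should spare the silyl ether and the diene.

Step 8
Reactants: 12 ketal silyl ether
Product: 13 C4 α-alcohol with C2 ketal
Conditions: Bu4NF, THF, 0 °C → rt
Reagents that add atoms: none
Why: Fluoride cleavage of the secondary silyl ether frees the C4 hydroxyl while the ketal and the alkenes are inert.

Step 9
Reactants: 13 C4 alcohol
Product: 14 C4 ketone with C2 ketal
Conditions: Dess–Martin periodinane, NaHCO3, CH2Cl2, 0 °C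
Reagents that add atoms: none
Why: Buffered Dess–Martin oxidation gives the C4 ketone under non-epimerising conditions, so the C5 stereocentre next to the vinyl group is kept.

Step 10
Reactants: 14 C4 ketone; 15 isopropylmagnesium chloride
Product: 16 C4 tertiary carbinol (isopropyl α, hydroxyl β) with C2 ketal
Conditions: CeCl3 (anhydrous), THF, −78 °C
Reagents that add atoms: isopropylmagnesium chloride (15), CC(C)[Mg]Cl
Why: The weakly basic organocerium reagent (Imamoto conditions) should add to the enolisable β,γ-unsaturated ketone without enolisation or hydride transfer, attacking anti to the adjacent C5 vinyl group so that the isopropyl group ends α and the hydroxyl β.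

Step 11
Reactants: 16 ketal carbinol
Product: 17 (2S,3S,4S)-4-hydroxy-2-methyl-2-[(2Z)-3-methylpenta-2,4-dien-1-yl]-4-(propan-2-yl)-3-vinylcyclopentan-1-one
Conditions: PPTS (cat.), acetone/H2O, 40 °C
Reagents that add atoms: water, O
Why: Mild acid hydrolysis of the dioxolane unmasks the C2 ketone under conditions too weak to dehydrate the tertiary β-hydroxyl.

Step 12
Reactants: 17 β-hydroxy ketone
Product: 18 anti-1,3-diol (C2 hydroxyl α, C4 hydroxyl β)
Conditions: Me4NBH(OAc)3, MeCN/AcOH, −30 → 0 °C
Reagents that add atoms: none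
Why: Evans–Saksena reduction delivers hydride intramolecularly from boron bound to the β C4 oxygen to the β face of the C2 ketone, which should give the anti diol with the C2 hydroxyl α, trans to the C1 methyl.

Step 13
Reactants: 18 diol; 19 acetic anhydride
Product: 20 C2 α-acetate with free C4 hydroxyl
Conditions: pyridine, DMAP (cat.), CH2Cl2, 0 °C → rt
Reagents that add atoms: acetic anhydride (19), CC(=O)OC(C)=O
Why: DMAP-catalysed acylation should esterify the secondary C2 hydroxyl only, the tertiary C4 hydroxyl being too hindered.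

Step 14
Reactants: 20 triene acetate
Product: 21 trans-fused hydroazulene 6,8-diene with C2 α-acetate and C4 β-hydroxyl
Conditions: second-generation Hoveyda–Grubbs catalyst (5 mol %), CH2Cl2 (5 mM), 40 °C
Reagents that add atoms: none
Why: Diene–ene ring-closing metathesis joins C6 and C7 with loss of ethene, the preformed (Z)-C8=C9 bond holding both termini for seven-ring closure, while attack at the internal trisubstituted alkene would need a strained trans-fused bicyclo[3.3.0]octene.

Step 15
Reactants: 21 diene alcohol
Product: 22 C4 trimethylsilyl ether of 21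
Conditions: Me3SiOTf, 2,6-lutidine, CH2Cl2, −78 °C
Reagents that add atoms: trimethylsilyl trifluoromethanesulfonate, C[Si](C)(C)OS(=O)(=O)C(F)(F)F
Why: Silyl triflate silylation caps the hindered tertiary hydroxyl, which removes a hydrogen-bond donor that could draw singlet oxygen to the β face and adds steric bulk there.

Step 16
Reactants: 22 silyl-capped diene; 23 dioxygen
Product: 24 6α,9α-endoperoxide with C7=C8 alkene
Conditions: O2 (1 atm), 5,10,15,20-tetraphenylporphyrin (1 mol %), white LEDs, CH2Cl2, −30 °C
Reagents that add atoms: dioxygen (23), O=O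
Why: The excited porphyrin sensitises triplet to singlet dioxygen, which adds suprafacially to C6 and C9 of the s-cis diene in a concerted (4+2) cycloaddition. The closest known reaction is the singlet-oxygen cycloaddition to cyclohepta-1,3-dienes, which gives 6,7-dioxabicyclo[3.2.2]non-8-enes. The six-membered 1,2-dioxene ring (O–C6–C7=C8–C9–O) is closed by this cycloaddition, both C–O bonds forming in one step as a peroxide bridge across the seven-membered ring. C6 and C9 are set together: suprafacial addition makes the two C–O bonds cis, and the axial C1 methyl and the C4 silyloxy group block the β face, so both oxygens should enter α, cis to H5. The step needs α-face selectivity and cycloaddition in preference to the ene reaction at H5, H10 or the C8 methyl; the ring-locked s-cis geometry, the low temperature and the absence of a free hydroxyl on the β face should secure this.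

Step 17
Reactants: 24 endoperoxide
Product: 26 6α,9α-dihydroxy-7-ene with C4 β-hydroxyl and C2 α-acetate, via silyl-protected enediol 25 (not isolated)
Conditions: thiourea, MeOH/H2O, rt; then PPTS (cat.), rt
Reagents that add atoms: none
Why: Thiourea reduces only the O–O bond, so the cis α,α enediol follows from the endoperoxide with C6–O, C9–O and the alkene intact, and acid methanolysis then removes the tertiary silyl ether before any acid-sensitive epoxide exists.

Step 18
Reactants: 26 enediol
Product: 27 8α,9α-epoxy-6α-alcohol with C7 methylene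
Conditions: [N,N′-bis(3,5-di-tert-butylsalicylidene)cyclohexane-1,2-diaminato]cobalt (divalent cobalt, 5 mol %), N-fluoro-2,4,6-trimethylpyridinium tetrafluoroborate, PhSiH3, acetone, 0 °C
Reagents that add atoms: none
Why: Cobalt-hydride hydrogen-atom transfer to C7 gives the tertiary C8 radical, and radical–polar crossover through an alkylcobalt species lets the adjacent C9 hydroxyl displace the metal (3-exo-tet), a known cycloisomerisation of allylic alcohols to epoxides, so that O9 stays on C9, the epoxide can only be cis-fused on the α face with the C8 methyl β, and no carbon radical is ever formed next to an existing epoxide.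

Step 19
Reactants: 27 epoxy alcohol; 28 4-methoxybenzoyl chloride
Product: 29 target CNP0317703.1
Conditions: Et3N, DMAP, CH2Cl2, 0 °C → rt
Reagents that add atoms: 4-methoxybenzoyl chloride (28), COc1ccc(C(Cl)=O)cc1
Why: DMAP-catalysed acylation should esterify the only secondary hydroxyl (C6), the tertiary C4 hydroxyl and the epoxide being inert to these basic conditions.

Compound list
1 | (2Z)-3-methylpent-2-en-4-yn-1-ol | C#C/C(C)=C\CO | starting material
2 | (2Z)-3-methylpenta-2,4-dien-1-ol | C=C/C(C)=C\CO | intermediate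
3 | (3Z)-5-bromo-3-methylpenta-1,3-diene | C=C/C(C)=C\CBr | intermediate
4 | (4S)-4-[(tert-butyldimethylsilyl)oxy]cyclopent-2-en-1-one | O=C1C=C[C@@H](O[Si](C)(C)C(C)(C)C)C1 | starting material
5 | (4S)-4-[(tert-butyldimethylsilyl)oxy]-2-iodocyclopent-2-en-1-one | O=C1C(I)=C[C@@H](O[Si](C)(C)C(C)(C)C)C1 | intermediate
6 | methylzinc chloride | C[Zn]Cl | starting material
7 | (4S)-4-[(tert-butyldimethylsilyl)oxy]-2-methylcyclopent-2-en-1-one | O=C1C(C)=C[C@@H](O[Si](C)(C)C(C)(C)C)C1 | intermediate
8 | vinylmagnesium bromide | C=C[Mg]Br | starting material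
9 | (3S,4S)-4-[(tert-butyldimethylsilyl)oxy]-2-methyl-1-[(trimethylsilyl)oxy]-3-vinylcyclopent-1-ene (vinyl trans to OTBS) | CC1=C(O[Si](C)(C)C)C[C@H](O[Si](C)(C)C(C)(C)C)[C@H]1C=C | intermediate
10 | lithium (3S,4S)-4-[(tert-butyldimethylsilyl)oxy]-2-methyl-3-vinylcyclopent-1-en-1-olate | CC1=C(O[Li])C[C@H](O[Si](C)(C)C(C)(C)C)[C@H]1C=C | intermediate
11 | (2S,3S,4S)-4-[(tert-butyldimethylsilyl)oxy]-2-methyl-2-[(2Z)-3-methylpenta-2,4-dien-1-yl]-3-vinylcyclopentan-1-one (C1 methyl β, C10 chain α, C5 vinyl β, C4 OTBS α) | C=C/C(C)=C\C[C@]1(C)C(=O)C[C@H](O[Si](C)(C)C(C)(C)C)[C@H]1C=C | intermediate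
12 | C2 ethylene ketal (dioxolane) of 11; C1 S, C4 S, C5 S | C=C/C(C)=C\C[C@]1(C)C2(OCCO2)C[C@H](O[Si](C)(C)C(C)(C)C)[C@H]1C=C | intermediate
13 | C4 α-alcohol with C2 dioxolane; C1 S, C4 S, C5 S | C=C/C(C)=C\C[C@]1(C)C2(OCCO2)C[C@H](O)[C@H]1C=C | intermediate
14 | C4 ketone with C2 dioxolane; C1 S, C5 S | C=C/C(C)=C\C[C@]1(C)C2(OCCO2)CC(=O)[C@H]1C=C | intermediate
15 | isopropylmagnesium chloride | CC(C)[Mg]Cl | starting material
16 | C4 tertiary carbinol with C2 dioxolane (isopropyl α, hydroxyl β); C1 S, C4 S, C5 S | C=C/C(C)=C\C[C@]1(C)C2(OCCO2)C[C@](O)(C(C)C)[C@H]1C=C | intermediate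
17 | (2S,3S,4S)-4-hydroxy-2-methyl-2-[(2Z)-3-methylpenta-2,4-dien-1-yl]-4-(propan-2-yl)-3-vinylcyclopentan-1-one | C=C/C(C)=C\C[C@]1(C)C(=O)C[C@](O)(C(C)C)[C@H]1C=C | intermediate
18 | anti-1,3-diol of the cyclopentane (C2 hydroxyl α, C4 hydroxyl β); C1 S, C2 R, C4 S, C5 S | C=C/C(C)=C\C[C@]1(C)[C@H](O)C[C@](O)(C(C)C)[C@H]1C=C | intermediate
19 | acetic anhydride | CC(=O)OC(C)=O | starting material
20 | C2 α-acetate of 18 with free C4 β-hydroxyl; C1 S, C2 R, C4 S, C5 S | C=C/C(C)=C\C[C@]1(C)[C@H](OC(C)=O)C[C@](O)(C(C)C)[C@H]1C=C | intermediate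
21 | trans-fused hydroazulene 6,8-diene (C6=C7–C8(CH3)=C9), C2 α-acetate, C4 β-hydroxyl α-isopropyl, C1 β-methyl; C1 S, C2 R, C4 S, C5 S | C1=CC(C)=CC[C@]2(C)[C@H](OC(C)=O)C[C@](O)(C(C)C)[C@@H]12 | intermediate
22 | C4 trimethylsilyl ether of 21 | C1=CC(C)=CC[C@]2(C)[C@H](OC(C)=O)C[C@](O[Si](C)(C)C)(C(C)C)[C@@H]12 | intermediate
23 | dioxygen | O=O | starting material
24 | 6α,9α-endoperoxide (C6–O–O–C9 bridge, C7=C8) with C2 α-acetate and C4 β-OTMS; C1 S, C2 R, C4 S, C5 R, C6 R, C9 R | O1O[C@@H]2C=C(C)[C@H]1C[C@]3(C)[C@H](OC(C)=O)C[C@](O[Si](C)(C)C)(C(C)C)[C@@H]23 | intermediate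
25 | 6α,9α-dihydroxy-7-ene with C4 β-OTMS and C2 α-acetate | O[C@@H]1C=C(C)[C@H](O)C[C@]2(C)[C@H](OC(C)=O)C[C@](O[Si](C)(C)C)(C(C)C)[C@@H]12 | intermediate
26 | 6α,9α-dihydroxy-7-ene with C4 β-hydroxyl and C2 α-acetate | O[C@@H]1C=C(C)[C@H](O)C[C@]2(C)[C@H](OC(C)=O)C[C@](O)(C(C)C)[C@@H]12 | intermediate
27 | 8α,9α-epoxy-6α-alcohol with C2 α-acetate and C4 β-hydroxyl; C1 S, C2 R, C4 S, C5 R, C6 R, C8 S, C9 R | O[C@@H]1C[C@]2(C)O[C@@H]2C[C@]3(C)[C@H](OC(C)=O)C[C@](O)(C(C)C)[C@@H]13 | intermediate
28 | 4-methoxybenzoyl chloride | COc1ccc(C(Cl)=O)cc1 | starting material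
29 | CNP0317703.1, the C6 α-(4-methoxybenzoate) of 27 | COc1ccc(C(=O)O[C@@H]2C[C@]3(C)O[C@@H]3C[C@]3(C)[C@H](OC(C)=O)C[C@](O)(C(C)C)[C@@H]23)cc1 | target

Total step count: 19. Longest linear sequence: 17 steps (steps 3 to 19, from enone 4); steps 1 and 2 make bromide 3, which joins at step 6.

Steps most likely to fail

Step 16. Singlet oxygen may attack the β face, the C4 isopropyl group may hinder the α face at C6, or ene-type hydroperoxidation at H5, H10 or the C8 methyl may compete with cycloaddition. The fallback sets out from diene 21 and brings in the two oxygens stepwise with known chemistry. Peracid epoxidation (mCPBA, NaHCO3, CH2Cl2, −20 °C) of the more electron-rich trisubstituted C8=C9 bond from the α face should give the 8α,9α-epoxy-6-ene F1. Ionisation of this vinyl epoxide by Pd(PPh3)4 (zerovalent palladium) and 1,4-syn addition of 4-methoxybenzoic acid (THF, 0 °C, net retention by double inversion) should give the C6 α-(4-methoxybenzoate) with free C9 α-hydroxyl and C7=C8 alkene F2. The cycloisomerisation conditions of step 18 applied to F2 then close the epoxide, so the fallback comes back to the route at target 29.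

Step 18. The cycloisomerisation may divert to a 1,2-hydride shift from C9 (giving the C9 ketone), to closure by the C6 hydroxyl to an oxetane, or to plain reduction of the alkene. The fallback sets out from triol 26. A Myers reductive 1,3-transposition at the less hindered allylic C9 hydroxyl (2-nitrobenzenesulfonylhydrazide, PPh3, diethyl azodicarboxylate, THF, −30 °C → rt) should pass through the Mitsunobu product, the C9 β N-(2-nitrobenzenesulfonyl)hydrazine F3, and the C9 β allylic diazene F4, whose sigmatropic loss of dinitrogen delivers hydrogen to C7 and gives the C6 α-hydroxy 8-ene F5. Hydroxyl-directed epoxidation (VO(acac)2, tBuOOH, CH2Cl2, 0 °C) on the α face then gives epoxy alcohol 27, where the fallback rejoins the route; in this case the epoxide oxygen comes from the hydroperoxide and not from O9.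

Step 14. Ring closure may stall because the C5 vinyl group sits between two fully substituted carbons, so that oligomerisation or catalyst decay wins. The fallback closes the ring earlier, on ketal 12, where C4 is only a secondary silyloxy carbon. Metathesis under the conditions of step 14 should give the bicyclic diene with C2 ketal and C4 α-OTBS F6, and the chemistry of steps 8 to 13 is then run on the bicycle: Bu4NF to the bicyclic C4 α-alcohol F7, Dess–Martin oxidation to the bicyclic C4 ketone F8, isopropylcerium addition from the α face (now also anti to the angular methyl) to the bicyclic C4 carbinol F9, ketal hydrolysis to the bicyclic β-hydroxy ketone F10, Evans–Saksena reduction to the bicyclic anti-diol F11, and acetylation, which returns to the route at diene 21.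

Further compounds
F1 | step 16 | 8α,9α-epoxy-6-ene (C2 α-acetate, C4 β-hydroxyl) | C1=C[C@]2(C)O[C@@H]2C[C@]3(C)[C@H](OC(C)=O)C[C@](O)(C(C)C)[C@@H]13
F2 | step 16 | C6 α-(4-methoxybenzoate) with free C9 α-hydroxyl and C7=C8 alkene | COc1ccc(C(=O)O[C@@H]2C=C(C)[C@H](O)C[C@]3(C)[C@H](OC(C)=O)C[C@](O)(C(C)C)[C@@H]23)cc1
F3 | step 18 | C9 β N-(2-nitrobenzenesulfonyl)hydrazine | O[C@@H]1C=C(C)[C@@H](N(N)S(=O)(=O)c3ccccc3[N+](=O)[O-])C[C@]2(C)[C@H](OC(C)=O)C[C@](O)(C(C)C)[C@@H]12
F4 | step 18 | C9 β allylic diazene | O[C@@H]1C=C(C)[C@@H](N=N)C[C@]2(C)[C@H](OC(C)=O)C[C@](O)(C(C)C)[C@@H]12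
F5 | step 18 | C6 α-hydroxy 8-ene (C7 methylene, C2 α-acetate, C4 β-hydroxyl) | O[C@@H]1CC(C)=CC[C@]2(C)[C@H](OC(C)=O)C[C@](O)(C(C)C)[C@@H]12
F6 | step 14 | bicyclic diene with C2 ketal and C4 α-OTBS | C1=CC(C)=CC[C@]2(C)C3(OCCO3)C[C@H](O[Si](C)(C)C(C)(C)C)[C@@H]12
F7 | step 14 | bicyclic C4 α-alcohol with C2 ketal | C1=CC(C)=CC[C@]2(C)C3(OCCO3)C[C@H](O)[C@@H]12
F8 | step 14 | bicyclic C4 ketone with C2 ketal | C1=CC(C)=CC[C@]2(C)C3(OCCO3)CC(=O)[C@@H]12
F9 | step 14 | bicyclic C4 carbinol with C2 ketal (isopropyl α, hydroxyl β) | C1=CC(C)=CC[C@]2(C)C3(OCCO3)C[C@](O)(C(C)C)[C@@H]12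
F10 | step 14 | bicyclic β-hydroxy ketone (C2 ketone, C4 β-hydroxyl) | C1=CC(C)=CC[C@]2(C)C(=O)C[C@](O)(C(C)C)[C@@H]12
F11 | step 14 | bicyclic anti-diol (C2 α-hydroxyl, C4 β-hydroxyl) | C1=CC(C)=CC[C@]2(C)[C@H](O)C[C@](O)(C(C)C)[C@@H]12
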